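**Retrosynthetic overview**
1. The oxirane is the last ring. It comes from hydroxyl-directed epoxidation of the 4E-olefin of a (1(10)Z,4E)-cyclodecadienolide.
2. The ten-membered carbocycle comes from ring-closing metathesis at C1=C10 of an allyl arm (C3 side) and a methallyl arm (C8 side). Both arms are installed by catalyst-controlled allylboration, of a C3 enal and of a C8 aldehyde.
3. The key disconnection is C7–C8. C7 (butenolide β-carbon) and C8 (formyl carbon) are both natural electrophiles, so C8 enters as the nucleophilic 1,3-dioxolan-2-yl radical, a masked formyl donor of acyl-anion type. This replaces the customary C6–C7 allyl-metal closure.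
4. That one step sets C7 and the contra-thermodynamic C11. It also delivers C8 already masked, so no protecting-group step is needed.
5. Ring order: γ-lactone (from (R)-glyceraldehyde acetonide, the source of C6), then carbocycle, then oxirane. C3–C5 come from a formyl ylide.

Assumption: atoms are located by germacranolide numbers (C1–C15, lactone C12–O–C6); 1 is taken as a purchasable bulk intermediate made from D-mannitol; TRIP = 3,3'-bis(2,4,6-triisopropylphenyl)-1,1'-binaphthyl-2,2'-diyl hydrogen phosphate.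

**Route**

Step 1
Reactants: 1 (R)-2,2-dimethyl-1,3-dioxolane-4-carbaldehyde; 2 ethyl 2-[bis(2,2,2-trifluoroethoxy)phosphoryl]propanoate
Product: 4 (5S)-5-(hydroxymethyl)-3-methylfuran-2(5H)-one, via Z-enoate acetonide 3 (not isolated)
Conditions: KN(SiMe3)2, 18-crown-6, THF, −78 °C; then 10% aq H2SO4, MeOH, rt
Reagents that add atoms: ethyl 2-[bis(2,2,2-trifluoroethoxy)phosphoryl]propanoate (2), CCOC(=O)C(C)P(=O)(OCC(F)(F)F)OCC(F)(F)F
Why: The Still–Gennari variant of the Horner–Wadsworth–Emmons olefination gives the Z-trisubstituted enoate, so acid removal of the acetonide leaves the C6 hydroxyl cis to the ester and it lactonises at once, while C6 comes unchanged from the chiral pool and no new stereocentre is made.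

Step 2 (key step)
Reactants: 4 (5S)-5-(hydroxymethyl)-3-methylfuran-2(5H)-one; 5 1,3-dioxolane
Product: 6 (3R,4S,5S)-4-(1,3-dioxolan-2-yl)-5-(hydroxymethyl)-3-methyloxolan-2-one
Conditions: Ph2CO (0.2 equiv), hν (medium-pressure Hg lamp, Pyrex), degassed 5 as solvent, 0 °C
Reagents that add atoms: 1,3-dioxolane (5), C1COCO1
Why: In this sensitised radical conjugate (Giese-type) addition, triplet benzophenone abstracts the acetal hydrogen of 5, the nucleophilic 1,3-dioxolan-2-yl radical (a masked formyl carbon acting as donor, an acyl-anion-type synthon) attacks the electrophilic β-carbon C7 opposite the C6 hydroxymethyl group (C7 trans), and the planar C11 radical then takes its hydrogen atom on the face away from the new acetal, leaving the methyl group cis to it (the kinetic, contra-thermodynamic C11 of the target).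

Step 3
Reactants: 6 (3R,4S,5S)-4-(1,3-dioxolan-2-yl)-5-(hydroxymethyl)-3-methyloxolan-2-one
Product: 7 (2S,3S,4R)-2-(hydroxymethyl)-4-methyl-5-oxooxolane-3-carbaldehyde
Conditions: CF3CO2H–H2O (4:1), CH2Cl2, 0 °C to rt
Reagents that add atoms: water, O
Why: This is an acid-catalysed acetal hydrolysis under conditions too mild for β-elimination of the acyloxy group or for enolisation at C7 and C11, so all three stereocentres are kept.

Step 4
Reactants: 7 (2S,3S,4R)-2-(hydroxymethyl)-4-methyl-5-oxooxolane-3-carbaldehyde; 8 4,4,5,5-tetramethyl-2-(2-methylprop-2-en-1-yl)-1,3,2-dioxaborolane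
Product: 9 (3R,4R,5S)-4-[(1R)-1-hydroxy-3-methylbut-3-en-1-yl]-5-(hydroxymethyl)-3-methyloxolan-2-one
Conditions: 8 (1.2 equiv), (R)-TRIP (5 mol %), toluene–CH2Cl2, −30 °C; aq work-up
Reagents that add atoms: 4,4,5,5-tetramethyl-2-(2-methylprop-2-en-1-yl)-1,3,2-dioxaborolane (8), CC(=C)CB1OC(C)(C)C(C)(C)O1
Why: In this chiral-phosphoric-acid-catalysed allylboration through a closed chair transition state, (R)-TRIP steers the methallyl group to the Re face of the aldehyde and so sets C8 as R under catalyst control, the primary alcohol being a spectator.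

Step 5
Reactants: 9 (3R,4R,5S)-4-[(1R)-1-hydroxy-3-methylbut-3-en-1-yl]-5-(hydroxymethyl)-3-methyloxolan-2-one; 10 2-(triphenyl-λ5-phosphanylidene)propanal
Product: 12 (2E)-3-{(2R,3R,4R)-3-[(1R)-1-hydroxy-3-methylbut-3-en-1-yl]-4-methyl-5-oxooxolan-2-yl}-2-methylprop-2-enal, via lactone aldehyde 11 (not isolated)
Conditions: TEMPO (0.1 equiv), PhI(OAc)2 (1.1 equiv), CH2Cl2, rt; then 10 (2 equiv), rt to 40 °C
Reagents that add atoms: 2-(triphenyl-λ5-phosphanylidene)propanal (10), CC(C=O)=P(c1ccccc1)(c1ccccc1)c1ccccc1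
Why: The oxoammonium (TEMPO) oxidation touches only the unhindered primary alcohol (a trans-fused lactol cannot form, so there is no over-oxidation), and the epimerisable α-acyloxy aldehyde is consumed in the same flask by an E-selective Wittig reaction of the stabilised formyl ylide, which fixes the 4E geometry without making or losing a stereocentre.

Step 6
Reactants: 12 (2E)-3-{(2R,3R,4R)-3-[(1R)-1-hydroxy-3-methylbut-3-en-1-yl]-4-methyl-5-oxooxolan-2-yl}-2-methylprop-2-enal; 13 (E)-2-methylbut-2-enoyl chloride (tigloyl chloride)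
Product: 14 (1R)-3-methyl-1-{(2R,3R,4R)-4-methyl-2-[(1E)-2-methyl-3-oxoprop-1-en-1-yl]-5-oxooxolan-3-yl}but-3-en-1-yl (2E)-2-methylbut-2-enoate
Conditions: 13 (1.5 equiv), pyridine, DMAP (0.1 equiv), CH2Cl2, 0 °C to rt
Reagents that add atoms: (E)-2-methylbut-2-enoyl chloride (13), C/C=C(\C)C(=O)Cl
Why: This DMAP-catalysed acylation of the only free hydroxyl group proceeds with retention at C8, pyridine being too weak a base to deconjugate the tigloyl unit or to epimerise C11.

Step 7
Reactants: 14 (1R)-3-methyl-1-{(2R,3R,4R)-4-methyl-2-[(1E)-2-methyl-3-oxoprop-1-en-1-yl]-5-oxooxolan-3-yl}but-3-en-1-yl (2E)-2-methylbut-2-enoate; 15 2-allyl-4,4,5,5-tetramethyl-1,3,2-dioxaborolane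
Product: 16 (1R)-1-{(2R,3R,4R)-2-[(1E,3S)-3-hydroxy-2-methylhexa-1,5-dien-1-yl]-4-methyl-5-oxooxolan-3-yl}-3-methylbut-3-en-1-yl (2E)-2-methylbut-2-enoate
Conditions: 15 (1.5 equiv), (S)-TRIP (10 mol %), toluene, −30 to 0 °C; aq work-up
Reagents that add atoms: 2-allyl-4,4,5,5-tetramethyl-1,3,2-dioxaborolane (15), C=CCB1OC(C)(C)C(C)(C)O1
Why: In this second catalyst-controlled allylboration, (S)-TRIP sends the allyl group to the Si face of the α-branched enal in a 1,2-sense, which sets C3 as S independently of the remote lactone stereocentres.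

Step 8
Reactants: 16 (1R)-1-{(2R,3R,4R)-2-[(1E,3S)-3-hydroxy-2-methylhexa-1,5-dien-1-yl]-4-methyl-5-oxooxolan-3-yl}-3-methylbut-3-en-1-yl (2E)-2-methylbut-2-enoate
Product: 17 (1(10)Z,4E,3S,6R,7R,8R,11R)-3-hydroxy-8-[(E)-2-methylbut-2-enoyloxy]germacra-1(10),4-dien-12,6-olide
Conditions: second-generation Hoveyda–Grubbs catalyst (H2IMes)Cl2Ru(=CH-C6H4-2-OiPr) (10 mol %, syringe pump), 1,4-benzoquinone (20 mol %), toluene (0.5 mM), 80 °C, Ar sparge
Reagents that add atoms: none
Why: In this ring-closing metathesis, ruthenium loads on the monosubstituted C1 vinyl group and closes onto the 1,1-disubstituted C10 olefin with loss of ethylene, the trisubstituted C4=C5 and tiglate olefins being inert, and the ten-membered ring that already holds one E olefin should take up the new trisubstituted olefin as the less strained Z isomer.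

Step 9
Reactants: 17 (1(10)Z,4E,3S,6R,7R,8R,11R)-3-hydroxy-8-[(E)-2-methylbut-2-enoyloxy]germacra-1(10),4-dien-12,6-olide
Product: 18 (1(10)Z,3S,4R,5R,6S,7R,8R,11R)-4,5-epoxy-3-hydroxy-8-[(E)-2-methylbut-2-enoyloxy]germacr-1(10)-en-12,6-olide (CNP0265652.4)
Conditions: VO(acac)2 (5 mol %), t-BuOOH (1.3 equiv, decane), CH2Cl2, 0 °C
Reagents that add atoms: tert-butyl hydroperoxide, CC(C)(C)OO
Why: This hydroxyl-directed vanadium-catalysed epoxidation picks the allylic C4=C5 olefin over the homoallylic C1=C10 and the electron-poor tiglate olefins, and because allylic 1,3-strain between C15 and the C6 substituents keeps H6 in the olefin plane, only the outer face (the one that carries the C3 hydroxyl) is open, giving the 4R,5R oxirane.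

**Compound list**
1 | (R)-2,2-dimethyl-1,3-dioxolane-4-carbaldehyde | CC1(C)OC[C@H](C=O)O1 | starting material
2 | ethyl 2-[bis(2,2,2-trifluoroethoxy)phosphoryl]propanoate (racemic) | CCOC(=O)C(C)P(=O)(OCC(F)(F)F)OCC(F)(F)F | starting material
3 | ethyl (Z)-3-[(4S)-2,2-dimethyl-1,3-dioxolan-4-yl]-2-methylprop-2-enoate | CCOC(=O)/C(C)=C\[C@H]1COC(C)(C)O1 | intermediate
4 | (5S)-5-(hydroxymethyl)-3-methylfuran-2(5H)-one | CC1=C[C@@H](CO)OC1=O | intermediate
5 | 1,3-dioxolane | C1COCO1 | starting material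
6 | (3R,4S,5S)-4-(1,3-dioxolan-2-yl)-5-(hydroxymethyl)-3-methyloxolan-2-one | OC[C@H]1OC(=O)[C@H](C)[C@@H]1C1OCCO1 | intermediate
7 | (2S,3S,4R)-2-(hydroxymethyl)-4-methyl-5-oxooxolane-3-carbaldehyde | OC[C@H]1OC(=O)[C@H](C)[C@@H]1C=O | intermediate
8 | 4,4,5,5-tetramethyl-2-(2-methylprop-2-en-1-yl)-1,3,2-dioxaborolane | CC(=C)CB1OC(C)(C)C(C)(C)O1 | starting material
9 | (3R,4R,5S)-4-[(1R)-1-hydroxy-3-methylbut-3-en-1-yl]-5-(hydroxymethyl)-3-methyloxolan-2-one | OC[C@H]1OC(=O)[C@H](C)[C@@H]1[C@H](O)CC(C)=C | intermediate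
10 | 2-(triphenyl-λ5-phosphanylidene)propanal | CC(C=O)=P(c1ccccc1)(c1ccccc1)c1ccccc1 | starting material
11 | (2S,3R,4R)-3-[(1R)-1-hydroxy-3-methylbut-3-en-1-yl]-4-methyl-5-oxooxolane-2-carbaldehyde | O=C[C@H]1OC(=O)[C@H](C)[C@@H]1[C@H](O)CC(C)=C | intermediate
12 | (2E)-3-{(2R,3R,4R)-3-[(1R)-1-hydroxy-3-methylbut-3-en-1-yl]-4-methyl-5-oxooxolan-2-yl}-2-methylprop-2-enal | O=C/C(C)=C/[C@H]1OC(=O)[C@H](C)[C@@H]1[C@H](O)CC(C)=C | intermediate
13 | (E)-2-methylbut-2-enoyl chloride | C/C=C(\C)C(=O)Cl | starting material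
14 | (1R)-3-methyl-1-{(2R,3R,4R)-4-methyl-2-[(1E)-2-methyl-3-oxoprop-1-en-1-yl]-5-oxooxolan-3-yl}but-3-en-1-yl (2E)-2-methylbut-2-enoate | O=C/C(C)=C/[C@H]1OC(=O)[C@H](C)[C@@H]1[C@H](OC(=O)/C(C)=C/C)CC(C)=C | intermediate
15 | 2-allyl-4,4,5,5-tetramethyl-1,3,2-dioxaborolane | C=CCB1OC(C)(C)C(C)(C)O1 | starting material
16 | (1R)-1-{(2R,3R,4R)-2-[(1E,3S)-3-hydroxy-2-methylhexa-1,5-dien-1-yl]-4-methyl-5-oxooxolan-3-yl}-3-methylbut-3-en-1-yl (2E)-2-methylbut-2-enoate | C=CC[C@H](O)/C(C)=C/[C@H]1OC(=O)[C@H](C)[C@@H]1[C@H](OC(=O)/C(C)=C/C)CC(C)=C | intermediate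
17 | (1(10)Z,4E,3S,6R,7R,8R,11R)-3-hydroxy-8-[(E)-2-methylbut-2-enoyloxy]germacra-1(10),4-dien-12,6-olide | C/C=C(\C)C(=O)O[C@@H]1C/C(C)=C\C[C@H](O)/C(C)=C/[C@H]2OC(=O)[C@H](C)[C@@H]21 | intermediate
18 | (1(10)Z,3S,4R,5R,6S,7R,8R,11R)-4,5-epoxy-3-hydroxy-8-[(E)-2-methylbut-2-enoyloxy]germacr-1(10)-en-12,6-olide | C/C=C(\C)C(=O)O[C@@H]1C/C(C)=C\C[C@H](O)[C@@]2(C)O[C@@H]2[C@H]2OC(=O)[C@H](C)[C@@H]21 | target

**Totals and risks**
Total step count: 9. Longest linear sequence: 9 (1 to 18). No protecting-group step is used.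

**Step 2 (radical addition).**
- Risks: the α-methyl acceptor may react slowly, dioxolan-4-yl adducts may form, or the C11 ratio may be modest.
- Fallback: polar instead of radical acyl-anion chemistry, setting out from 4 and coming back at 7.
- TBSCl and imidazole give the silyl ether F1.
- 2-Lithio-1,3-dithiane in THF–DMPU at −78 °C adds 1,4 opposite the silyloxymethyl group. The lithium enolate is quenched at −78 °C with 2,6-di-tert-butylphenol on the face away from the bulky dithiane, which gives the dithianyl lactone F2.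
- MeI and CaCO3 in aqueous MeCN free the silyloxy aldehyde F3.
- Aqueous HF in MeCN removes silicon and returns 7.

**Step 8 (ring-closing metathesis).**
- Risks: oligomerisation, olefin migration, or a ring too strained to close while the rigid 4E-olefin is present.
- Fallback: build the oxirane before the carbocycle, setting out from 14 and coming back at 18.
- NaBH4 and CeCl3·7H2O in MeOH at −78 °C reduce only the enal, to the allylic alcohol F4.
- Ti(OiPr)4, D-(−)-diisopropyl tartrate and t-BuOOH (4 Å sieves, CH2Cl2, −20 °C) give the epoxy alcohol F5. Reagent and substrate bias are matched here.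
- Dess–Martin periodinane gives the epoxy aldehyde F6.
- Boronate 15 and (S)-TRIP give the epoxy triene alcohol F7.
- Metathesis of F7 then forms a ring with a single endocyclic olefin and a pre-bent C3–C6 segment, and it delivers 18 directly.

**Step 9 (epoxidation).**
- Risks: vanadium may deliver oxygen through the flipped olefin conformer (wrong face) or touch the homoallylic C1=C10 olefin.
- Fallback: use a matched directing group and then invert it, setting out from 14 and coming back at 18.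
- Boronate 15 and (R)-TRIP give the 3R alcohol F8.
- Metathesis gives the 3-epi macrocycle F9. Its hydroxyl lies at a small dihedral angle to the exposed olefin face, so the directing effect and the allylic strain reinforce each other.
- VO(acac)2 and t-BuOOH give the 3-epi epoxide F10.
- A Mitsunobu reaction (4-nitrobenzoic acid, DIAD, PPh3) inverts C3 to the inverted 4-nitrobenzoate F11.
- K2CO3 in MeOH at −10 °C cleaves only this activated ester and returns 18.

**Further compounds**
F1 | step 2 | silyl ether, (5S)-5-{[tert-butyl(dimethyl)silyl]oxymethyl}-3-methylfuran-2(5H)-one | CC1=C[C@@H](CO[Si](C)(C)C(C)(C)C)OC1=O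
F2 | step 2 | dithianyl lactone, 4-(1,3-dithian-2-yl) analogue of 6 as its silyl ether | CC(C)(C)[Si](C)(C)OC[C@H]1OC(=O)[C@H](C)[C@@H]1C1SCCCS1
F3 | step 2 | silyloxy aldehyde, silyl ether of 7 | CC(C)(C)[Si](C)(C)OC[C@H]1OC(=O)[C@H](C)[C@@H]1C=O
F4 | step 8 | allylic alcohol, 1,2-reduction product of 14 | OC/C(C)=C/[C@H]1OC(=O)[C@H](C)[C@@H]1[C@H](OC(=O)/C(C)=C/C)CC(C)=C
F5 | step 8 | epoxy alcohol, oxirane configured as in 18 | OC[C@@]1(C)O[C@@H]1[C@H]1OC(=O)[C@H](C)[C@@H]1[C@H](OC(=O)/C(C)=C/C)CC(C)=C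
F6 | step 8 | epoxy aldehyde, oxidation product of F5 | O=C[C@@]1(C)O[C@@H]1[C@H]1OC(=O)[C@H](C)[C@@H]1[C@H](OC(=O)/C(C)=C/C)CC(C)=C
F7 | step 8 | epoxy triene alcohol, 3S, the seco form of 18 | C=CC[C@H](O)[C@@]1(C)O[C@@H]1[C@H]1OC(=O)[C@H](C)[C@@H]1[C@H](OC(=O)/C(C)=C/C)CC(C)=C
F8 | step 9 | 3R alcohol, C3 epimer of 16 | C=CC[C@@H](O)/C(C)=C/[C@H]1OC(=O)[C@H](C)[C@@H]1[C@H](OC(=O)/C(C)=C/C)CC(C)=C
F9 | step 9 | 3-epi macrocycle, C3 epimer of 17 | C/C=C(\C)C(=O)O[C@@H]1C/C(C)=C\C[C@@H](O)/C(C)=C/[C@H]2OC(=O)[C@H](C)[C@@H]21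
F10 | step 9 | 3-epi epoxide, C3 epimer of 18 | C/C=C(\C)C(=O)O[C@@H]1C/C(C)=C\C[C@@H](O)[C@@]2(C)O[C@@H]2[C@H]2OC(=O)[C@H](C)[C@@H]21
F11 | step 9 | inverted 4-nitrobenzoate, 3-O-(4-nitrobenzoyl) derivative of 18 | C/C=C(\C)C(=O)O[C@@H]1C/C(C)=C\C[C@H](OC(=O)c3ccc(cc3)[N+](=O)[O-])[C@@]2(C)O[C@@H]2[C@H]2OC(=O)[C@H](C)[C@@H]21
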